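Everything rests on cutting the O1–C8a aryl ether bond of ring C. An open-chain (1S)-1,3-diarylpropane-1,3-diol that carries bromine on the future C8a is closed by copper-catalysed intramolecular O-arylation, which makes ring C in one operation. The step exploits two features. The C2 stereocentre sits on O1, so its C–O bond, fixed earlier by asymmetric transfer hydrogenation, stays intact throughout. Only the C2 hydroxyl can reach C8a through a six-membered ring, the C4 hydroxyl being limited to a four-membered one. C4 stays a carbinol until after ring closure, and both phenols are MOM ethers.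

Key step: step 9

Remark: C3 of the diol (the later C4) is formed racemic and carried as both epimers, because this carbon becomes the carbonyl carbon in step 10; only C2 needs control. Starting materials 1, 2 and 9 are assumed to be catalogue compounds.

Step 1
Reactants: 1 1-(3,4-dihydroxyphenyl)ethanone; 2 3-chloro-3-methylbut-1-yne
Product: 3 1-[3-hydroxy-4-(2-methylbut-3-yn-2-yloxy)phenyl]ethanone
Conditions: DBU (1.05 equiv), CuCl2·2H2O (1 mol %), MeCN, 0 °C to rt
Reagents that add atoms: none
Why: With one equivalent of base only the more acidic hydroxyl para to the acetyl group is ionised, and this phenoxide is O-alkylated by the tertiary propargylic chloride in a copper-catalysed propargylic substitution (Godfrey-type ether synthesis via a copper acetylide).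

Step 2
Reactants: 3 1-[3-hydroxy-4-(2-methylbut-3-yn-2-yloxy)phenyl]ethanone
Product: 4 1-[3-(methoxymethoxy)-4-(2-methylbut-3-yn-2-yloxy)phenyl]ethanone
Conditions: MOMCl, iPr2NEt, CH2Cl2, 0 °C to rt
Reagents that add atoms: chloromethyl methyl ether (MOMCl), COCCl
Why: Williamson-type O-alkylation (MOM protection) of the remaining phenol masks it for the enolate chemistry to come and leaves ketone and alkyne untouched.

Step 3
Reactants: 4 1-[3-(methoxymethoxy)-4-(2-methylbut-3-yn-2-yloxy)phenyl]ethanone
Product: 5 1-[3-(methoxymethoxy)-4-(2-methylbut-3-en-2-yloxy)phenyl]ethanone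
Conditions: H2 (1 atm), Pd/CaCO3 poisoned with Pb (Lindlar catalyst), quinoline, EtOAc, rt
Reagents that add atoms: none
Why: Lindlar semihydrogenation, in which the lead- and quinoline-poisoned palladium surface adds one equivalent of hydrogen to the terminal alkyne and stops at the 1,1-dimethylallyl ether without touching the aryl ketone.

Step 4
Reactants: 5 1-[3-(methoxymethoxy)-4-(2-methylbut-3-en-2-yloxy)phenyl]ethanone
Product: 7 1-[4-hydroxy-3-(methoxymethoxy)-5-(3-methylbut-2-en-1-yl)phenyl]ethanone, via ortho-dienone 6 (not isolated)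
Conditions: PhNEt2, 160 °C, Ar
Reagents that add atoms: none
Why: Aromatic Claisen rearrangement, in which the [3,3]-sigmatropic shift transfers the allyl unit with allylic inversion to C5, the only unsubstituted ortho carbon, turning the 1,1-dimethylallyl ether into the linear prenyl group before dienone 6 tautomerises to the phenol.

Step 5
Reactants: 7 1-[4-hydroxy-3-(methoxymethoxy)-5-(3-methylbut-2-en-1-yl)phenyl]ethanone
Product: 8 1-[4-methoxy-3-(methoxymethoxy)-5-(3-methylbut-2-en-1-yl)phenyl]ethanone
Conditions: MeI, K2CO3, acetone, reflux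
Reagents that add atoms: iodomethane (MeI), CI
Why: Williamson O-methylation of the phenoxide with iodomethane, in which carbonate does not deprotonate the methyl ketone, so only the phenol reacts.

Step 6
Reactants: 9 2-bromo-4-hydroxybenzaldehyde
Product: 10 2-bromo-4-(methoxymethoxy)benzaldehyde
Conditions: MOMCl, iPr2NEt, CH2Cl2, 0 °C to rt
Reagents that add atoms: chloromethyl methyl ether (MOMCl), COCCl
Why: MOM protection of the acidic para-formyl phenol by O-alkylation, to which the aldehyde and the aryl bromide are inert.

Step 7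
Reactants: 8 1-[4-methoxy-3-(methoxymethoxy)-5-(3-methylbut-2-en-1-yl)phenyl]ethanone; 10 2-bromo-4-(methoxymethoxy)benzaldehyde
Product: 12 rac-3-[2-bromo-4-(methoxymethoxy)phenyl]-3-hydroxy-1-[4-methoxy-3-(methoxymethoxy)-5-(3-methylbut-2-en-1-yl)phenyl]propan-1-one, via lithium enolate 11 (not isolated)
Conditions: LDA (1.1 equiv), THF, −78 °C; then 10, −78 °C; AcOH quench at −78 °C
Reagents that add atoms: none
Why: Directed crossed aldol addition, in which the preformed kinetic lithium enolate 11 adds to the non-enolisable aldehyde 10 at −78 °C and the cold acidic quench prevents retro-aldol and dehydration; the new carbinol is racemic by design because it becomes the C4 carbonyl carbon.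

Step 8
Reactants: 12 rac-3-[2-bromo-4-(methoxymethoxy)phenyl]-3-hydroxy-1-[4-methoxy-3-(methoxymethoxy)-5-(3-methylbut-2-en-1-yl)phenyl]propan-1-one
Product: 13 (1S,3RS)-3-[2-bromo-4-(methoxymethoxy)phenyl]-1-[4-methoxy-3-(methoxymethoxy)-5-(3-methylbut-2-en-1-yl)phenyl]propane-1,3-diol (C1 is S; both C3 epimers)
Conditions: RuCl[(S,S)-TsDPEN](p-cymene) (2 mol %), HCO2H/Et3N (5:2), EtOAc, 35 °C
Reagents that add atoms: none
Why: Noyori asymmetric transfer hydrogenation, in which the ruthenium hydride of the (S,S)-TsDPEN complex delivers hydride to the aryl ketone through the usual six-membered CH/π-organised transition state, which for aryl alkyl ketones should give the (S)-carbinol under catalyst control irrespective of the remote C3 centre, while the alkene, the aryl bromide and the MOM ethers are inert to formate.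

Step 9
Reactants: 13 (1S,3RS)-3-[2-bromo-4-(methoxymethoxy)phenyl]-1-[4-methoxy-3-(methoxymethoxy)-5-(3-methylbut-2-en-1-yl)phenyl]propane-1,3-diol
Product: 14 (2S,4RS)-7-(methoxymethoxy)-2-[4-methoxy-3-(methoxymethoxy)-5-(3-methylbut-2-en-1-yl)phenyl]-3,4-dihydro-2H-chromen-4-ol (C2 is S; both C4 epimers)
Conditions: CuI (10 mol %), 3,4,7,8-tetramethyl-1,10-phenanthroline (20 mol %), Cs2CO3 (2 equiv), toluene (0.03 M), 110 °C, Ar
Reagents that add atoms: none
Why: Carbonate deprotonates the C1 hydroxyl (the future C2–OH), the phenanthroline-bound monovalent copper alkoxide inserts into the neighbouring C–Br bond by oxidative addition, and C–O reductive elimination from the resulting trivalent arylcopper alkoxide forges O1–C8a and returns the catalyst. The closest known reaction type is the Ullmann–Buchwald copper-catalysed intramolecular O-arylation of secondary alcohols with aryl bromides, which is established for chromans. Ring C closes in a 6-exo sense at the sp2 carbon (the C–Br bond lies outside the new ring) through a seven-membered cupracycle. No stereocentre is created; C2 keeps its (S) configuration because only its O–H bond reacts, and the C4 carbinol passes through unchanged in either configuration. The selectivity needed is between the two hydroxyls and against intermolecular coupling: attack by the C4 oxygen would demand a four-membered ring, and high dilution favours the intramolecular path. Holding C4 at the alcohol level removes the retro-aldol and dehydration channels that a β-hydroxy ketone would have under carbonate at 110 °C.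

Step 10
Reactants: 14 (2S,4RS)-7-(methoxymethoxy)-2-[4-methoxy-3-(methoxymethoxy)-5-(3-methylbut-2-en-1-yl)phenyl]-3,4-dihydro-2H-chromen-4-ol
Product: 15 (2S)-7-(methoxymethoxy)-2-[4-methoxy-3-(methoxymethoxy)-5-(3-methylbut-2-en-1-yl)phenyl]-2,3-dihydro-4H-chromen-4-one
Conditions: Dess–Martin periodinane (1.3 equiv), NaHCO3, CH2Cl2, 0 °C to rt
Reagents that add atoms: none
Why: Dess–Martin oxidation of the secondary benzylic alcohol converts both C4 epimers into the same ketone under near-neutral buffered conditions, so the base-sensitive C2 centre is not opened to the chalcone and the prenyl alkene is untouched.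

Step 11
Reactants: 15 (2S)-7-(methoxymethoxy)-2-[4-methoxy-3-(methoxymethoxy)-5-(3-methylbut-2-en-1-yl)phenyl]-2,3-dihydro-4H-chromen-4-one
Product: 16 erylatissin C, (2S)-7-hydroxy-2-[3-hydroxy-4-methoxy-5-(3-methylbut-2-en-1-yl)phenyl]-2,3-dihydro-4H-chromen-4-one
Conditions: HCl (2 M in MeOH), THF co-solvent, rt to 40 °C; neutral work-up
Reagents that add atoms: none
Why: Acid-catalysed transacetalisation of the two aryl MOM ethers to methanol should free both phenols under dilute acid, which the prenyl group tolerates because no free hydroxyl lies ortho to it (no chroman formation) and which should not open the flavanone at C2; base is avoided in work-up.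

Compound list
1 | 1-(3,4-dihydroxyphenyl)ethanone | CC(=O)c1ccc(O)c(O)c1 | starting material
2 | 3-chloro-3-methylbut-1-yne | CC(C)(Cl)C#C | starting material
3 | 1-[3-hydroxy-4-(2-methylbut-3-yn-2-yloxy)phenyl]ethanone | CC(=O)c1ccc(OC(C)(C)C#C)c(O)c1 | intermediate
4 | 1-[3-(methoxymethoxy)-4-(2-methylbut-3-yn-2-yloxy)phenyl]ethanone | CC(=O)c1ccc(OC(C)(C)C#C)c(OCOC)c1 | intermediate
5 | 1-[3-(methoxymethoxy)-4-(2-methylbut-3-en-2-yloxy)phenyl]ethanone | CC(=O)c1ccc(OC(C)(C)C=C)c(OCOC)c1 | intermediate
6 | 4-acetyl-2-(methoxymethoxy)-6-(3-methylbut-2-en-1-yl)cyclohexa-2,4-dien-1-one (racemic, transient) | CC(=O)C1=CC(CC=C(C)C)C(=O)C(OCOC)=C1 | intermediate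
7 | 1-[4-hydroxy-3-(methoxymethoxy)-5-(3-methylbut-2-en-1-yl)phenyl]ethanone | CC(=O)c1cc(CC=C(C)C)c(O)c(OCOC)c1 | intermediate
8 | 1-[4-methoxy-3-(methoxymethoxy)-5-(3-methylbut-2-en-1-yl)phenyl]ethanone | CC(=O)c1cc(CC=C(C)C)c(OC)c(OCOC)c1 | intermediate
9 | 2-bromo-4-hydroxybenzaldehyde | O=Cc1ccc(O)cc1Br | starting material
10 | 2-bromo-4-(methoxymethoxy)benzaldehyde | O=Cc1ccc(OCOC)cc1Br | intermediate
11 | lithium enolate of 8, lithium 1-[4-methoxy-3-(methoxymethoxy)-5-(3-methylbut-2-en-1-yl)phenyl]ethen-1-olate | [Li]OC(=C)c1cc(CC=C(C)C)c(OC)c(OCOC)c1 | intermediate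
12 | rac-3-[2-bromo-4-(methoxymethoxy)phenyl]-3-hydroxy-1-[4-methoxy-3-(methoxymethoxy)-5-(3-methylbut-2-en-1-yl)phenyl]propan-1-one | COc1c(OCOC)cc(C(=O)CC(O)c2ccc(OCOC)cc2Br)cc1CC=C(C)C | intermediate
13 | (1S,3RS)-3-[2-bromo-4-(methoxymethoxy)phenyl]-1-[4-methoxy-3-(methoxymethoxy)-5-(3-methylbut-2-en-1-yl)phenyl]propane-1,3-diol (C3 epimer mixture, C3 left open in the SMILES) | COc1c(OCOC)cc([C@@H](O)CC(O)c2ccc(OCOC)cc2Br)cc1CC=C(C)C | intermediate
14 | (2S,4RS)-7-(methoxymethoxy)-2-[4-methoxy-3-(methoxymethoxy)-5-(3-methylbut-2-en-1-yl)phenyl]-3,4-dihydro-2H-chromen-4-ol (C4 epimer mixture, C4 left open in the SMILES) | COc1c(OCOC)cc([C@@H]2CC(O)c3ccc(OCOC)cc3O2)cc1CC=C(C)C | intermediate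
15 | (2S)-7-(methoxymethoxy)-2-[4-methoxy-3-(methoxymethoxy)-5-(3-methylbut-2-en-1-yl)phenyl]-2,3-dihydro-4H-chromen-4-one | COc1c(OCOC)cc([C@@H]2CC(=O)c3ccc(OCOC)cc3O2)cc1CC=C(C)C | intermediate
16 | erylatissin C, (2S)-7-hydroxy-2-[3-hydroxy-4-methoxy-5-(3-methylbut-2-en-1-yl)phenyl]-2,3-dihydro-4H-chromen-4-one | COc1c(O)cc([C@@H]2CC(=O)c3ccc(O)cc3O2)cc1CC=C(C)C | target

Total step count: 11 steps.
Longest linear sequence: 10 steps (steps 1–5 and 7–11); step 6 is a one-step branch.

Steps most likely to fail

Step 9 (ring closure). Oxidative addition of the copper alkoxide into the aryl–bromine bond may be too slow at this electron-rich ring, so that reductive loss of bromine or thermal decomposition of the diol takes over. The fallback changes the catalytic manifold to palladium-catalysed Buchwald–Hartwig etherification, setting out from diol 13 and returning at flavan-4-ol 14. It would use Pd(OAc)2, 2-(di-tert-butylphosphino)-1,1'-binaphthyl and Cs2CO3 in toluene at 70–80 °C. Zerovalent palladium inserts into the C–Br bond, and the bulky phosphine drives C–O reductive elimination from the divalent arylpalladium alkoxide ahead of β-hydride elimination. The C2–O bond is again untouched; no compound outside the list arises (F0).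

Step 1 (site-selective propargylation). Discrimination between the two phenolic hydroxyls may be poor, or double alkylation may occur, with the reactive tertiary propargylic electrophile. The fallback separates site selection from the difficult alkylation, setting out from 1 and returning at 4. Benzylation at the para hydroxyl (BnBr, NaHCO3, NaI, DMF, 40 °C) would give 1-[4-(benzyloxy)-3-hydroxyphenyl]ethanone F1. MOM protection (MOMCl, iPr2NEt, CH2Cl2) would give 1-[4-(benzyloxy)-3-(methoxymethoxy)phenyl]ethanone F2. Hydrogenolysis (H2, Pd/C, EtOAc) would give 1-[4-hydroxy-3-(methoxymethoxy)phenyl]ethanone F3. Its single free phenol is then propargylated with 2 (DBU, CuCl2·2H2O, MeCN) to give 4.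

Step 8 (asymmetric transfer hydrogenation). Hydride transfer to the electron-rich ketone may be sluggish, or facial selectivity may erode because of the free β-hydroxyl. The fallback switches to oxazaborolidine-catalysed borane reduction of a protected substrate, setting out from 12 and returning at 13. Silylation (TBSOTf, 2,6-lutidine, CH2Cl2, −78 °C) would give rac-3-[2-bromo-4-(methoxymethoxy)phenyl]-3-[(tert-butyldimethylsilyl)oxy]-1-[4-methoxy-3-(methoxymethoxy)-5-(3-methylbut-2-en-1-yl)phenyl]propan-1-one F4. Corey–Bakshi–Shibata reduction with (R)-2-methyl-CBS-oxazaborolidine (20 mol %) and catecholborane in toluene at −78 °C would give (1S)-3-[2-bromo-4-(methoxymethoxy)phenyl]-3-[(tert-butyldimethylsilyl)oxy]-1-[4-methoxy-3-(methoxymethoxy)-5-(3-methylbut-2-en-1-yl)phenyl]propan-1-ol F5. Catecholborane is chosen because it does not hydroborate the prenyl group. Desilylation (TBAF, THF, 0 °C) then gives 13.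

Further compounds
F0 | step 9 | none | none
F1 | step 1 | 1-[4-(benzyloxy)-3-hydroxyphenyl]ethanone | CC(=O)c1ccc(OCc2ccccc2)c(O)c1
F2 | step 1 | 1-[4-(benzyloxy)-3-(methoxymethoxy)phenyl]ethanone | CC(=O)c1ccc(OCc2ccccc2)c(OCOC)c1
F3 | step 1 | 1-[4-hydroxy-3-(methoxymethoxy)phenyl]ethanone | CC(=O)c1ccc(O)c(OCOC)c1
F4 | step 8 | rac-3-[2-bromo-4-(methoxymethoxy)phenyl]-3-[(tert-butyldimethylsilyl)oxy]-1-[4-methoxy-3-(methoxymethoxy)-5-(3-methylbut-2-en-1-yl)phenyl]propan-1-one | COc1c(OCOC)cc(C(=O)CC(O[Si](C)(C)C(C)(C)C)c2ccc(OCOC)cc2Br)cc1CC=C(C)C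
F5 | step 8 | (1S)-3-[2-bromo-4-(methoxymethoxy)phenyl]-3-[(tert-butyldimethylsilyl)oxy]-1-[4-methoxy-3-(methoxymethoxy)-5-(3-methylbut-2-en-1-yl)phenyl]propan-1-ol (both C3 epimers) | COc1c(OCOC)cc([C@@H](O)CC(O[Si](C)(C)C(C)(C)C)c2ccc(OCOC)cc2Br)cc1CC=C(C)C
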